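## Retrosynthesis

Iridoid numbering is used throughout: C1 acetal, O2, C3, C4 (CO2Me), C5, C6=C7, C8 (quaternary, O-bearing), C9, C10 (CH–O), C11/C12 (lactone carbons), C13 (benzylidene CH).

1. Prismatomerin comes from an E-selective aldol condensation of 4-(TBSO)benzaldehyde with the saturated spirolactone-acetal **9**.
2. **9** comes from intramolecular oxa-Michael closure of the C1 lactol oxygen onto spiro-butenolide **8**. This closes the THF acetal and sets C10 and C1.
3. **8** comes from an intramolecular HWE reaction of the phosphonoacetate of tertiary α-hydroxy aldehyde **5**. This closes the lactone ring.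
4. **5** comes from Rubottom α-hydroxylation of the silyl dienol ether of the genipin-derived enal. This puts O on C8 from the convex face and moves the alkene to C6=C7.
5. Ring order: the dihydropyran–cyclopentene comes from genipin; then the lactone (HWE), the THF acetal (oxa-Michael) and last the exocyclic alkylidene.

Assumptions: (−)-genipin (1R,4aS,7aS) and 4-(TBSO)benzaldehyde are commercial. The C1 anomeric centre of lactol intermediates is an equilibrating mixture and is left unspecified.

## Route

**Step 1**
Reactants: **1** (−)-genipin
Product: **2** enal (C10 aldehyde)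
Conditions: activated MnO2 (10 equiv), CH2Cl2, rt
Reagents that add atoms: none
Why: MnO2 oxidises the allylic primary alcohol selectively over the lactol. No stereocentre is touched (C5 and C9 are retained from genipin).

**Step 2**
Reactants: **2**
Product: **3** C1-OTBS enal
Conditions: TBSCl, imidazole, DMF, 0 °C to rt
Reagents that add atoms: TBSCl, CC(C)(C)[Si](C)(C)Cl
Why: Silylation of the lactol OH protects it through the acylation and HWE steps. The anomeric mixture is irrelevant because C1 is re-set in Step 7.

**Step 3**
Reactants: **3**
Product: **4** TMS dienol ether (O–C10H=C8–C7=C6). It is used crude.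
Conditions: TMSOTf, Et3N, CH2Cl2, −78 °C to 0 °C
Reagents that add atoms: TMSOTf, C[Si](C)(C)OS(=O)(=O)C(F)(F)F
Why: Soft enolisation of the enal removes the only γ-H (C6–H), giving the 1-siloxy-1,3-diene. This sets up the α-oxygenation with alkene transposition.

**Step 4**
Reactants: **4**
Product: **5** α-hydroxy aldehyde (C8–OH, C10 CHO, C6=C7)
Conditions: DMDO, acetone/CH2Cl2, −78 °C; then NH4F, MeOH, 0 °C
Reagents that add atoms: DMDO, CC1(C)OO1
Why: Rubottom oxidation epoxidises the electron-rich C8=C10 enol ether from the convex face (the H5/H9 face, trans to C1). The siloxy epoxide opens and the silyl group migrates to the C8 oxygen, and NH4F then removes it. This sets the C8 quaternary configuration and leaves C6=C7 in place.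

**Step 5**
Reactants: **5**; **6** diethylphosphonoacetic acid
Product: **7** phosphonoacetate of the C8 tertiary alcohol
Conditions: EDC·HCl, cat. DMAP, CH2Cl2, 0 °C
Reagents that add atoms: none (**6** is the reactant)
Why: Steglich esterification of the tertiary alcohol. C8 is untouched, so its configuration is retained.

**Step 6**
Reactants: **7**
Product: **8** spiro-butenolide with C10=C11
Conditions: DBU, LiCl, MeCN, 0 °C to rt
Reagents that add atoms: none
Why: Masamune–Roush intramolecular Horner–Wadsworth–Emmons reaction. The stabilised phosphonate carbanion closes onto the non-enolisable C10 aldehyde (5-exo), forming the γ-lactone ring as a butenolide with no new stereocentre.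

**Step 7**
Reactants: **8**
Product: **9** saturated spirolactone with the cis-fused THF acetal
Conditions: TBAF, THF, 0 °C
Reagents that add atoms: none
Why: Fluoride unmasks the C1 lactol alkoxide, which undergoes intramolecular oxa-Michael addition to C10 of the butenolide. Only the cis-fused bicyclic acetal is geometrically accessible, so C10 and C1 are set with the target configuration. The C11 enolate is protonated.

**Step 8**
Reactants: **9**; **10** 4-(TBSO)benzaldehyde
Product: **11** β-hydroxy lactone (C11/C13 mixture)
Conditions: LiHMDS (1.1 equiv) added to a premixed solution of **9** and **10**, THF, −78 °C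
Reagents that add atoms: none (**10** is the reactant)
Why: Lactone enolate aldol, trapped in situ by the aldehyde. The two new centres are destroyed in the next step.

**Step 9**
Reactants: **11**
Product: **12** E-arylidene lactone (TBS aryl ether)
Conditions: MsCl, Et3N, CH2Cl2, 0 °C; then DBU, rt
Reagents that add atoms: none in the product (MsCl, CS(=O)(=O)Cl, is used only transiently and the mesylate is lost)
Why: E1cB elimination of the β-mesylate through the lactone enolate gives the thermodynamically favoured E alkene (aryl trans to the lactone C=O), as in the target.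

**Step 10**
Reactants: **12**
Product: **13** prismatomerin
Conditions: TBAF, AcOH (buffer), THF, 0 °C
Reagents that add atoms: none
Why: Buffered fluoride removes the aryl TBS ether without opening the lactone or acetal.

## Compound list

1 | (−)-genipin, methyl (1R,4aS,7aS)-1-hydroxy-7-(hydroxymethyl)-1,4a,5,7a-tetrahydrocyclopenta[c]pyran-4-carboxylate | COC(=O)C1=CO[C@@H](O)[C@@H]2C(CO)=CC[C@H]12 | starting material
2 | 10-oxo-genipin (enal, C1 lactol free) | COC(=O)C1=CO[C@@H](O)[C@@H]2C(C=O)=CC[C@H]12 | intermediate
3 | C1-O-TBS enal (anomeric mixture) | COC(=O)C1=COC(O[Si](C)(C)C(C)(C)C)[C@@H]2C(C=O)=CC[C@H]12 | intermediate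
4 | TMS dienol ether of 3 (not isolated) | COC(=O)C1=COC(O[Si](C)(C)C(C)(C)C)[C@@H]2C(=CO[Si](C)(C)C)C=C[C@H]12 | intermediate
5 | C8-hydroxy, C10-aldehyde, C6=C7 (C1-OTBS) | COC(=O)C1=COC(O[Si](C)(C)C(C)(C)C)[C@@H]2[C@@](C=O)(O)C=C[C@H]12 | intermediate
6 | diethylphosphonoacetic acid | CCOP(=O)(CC(=O)O)OCC | starting material
7 | phosphonoacetate ester of 5 | COC(=O)C1=COC(O[Si](C)(C)C(C)(C)C)[C@@H]2[C@@](C=O)(OC(=O)CP(=O)(OCC)OCC)C=C[C@H]12 | intermediate
8 | spiro-butenolide (C1-OTBS) | COC(=O)C1=COC(O[Si](C)(C)C(C)(C)C)[C@@H]2[C@]3(C=C[C@H]12)OC(=O)C=C3 | intermediate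
9 | saturated spirolactone acetal (11,13-dihydro target skeleton) | COC(=O)C1=CO[C@@H]2O[C@H]3CC(=O)O[C@]34C=C[C@H]1[C@H]24 | intermediate
10 | 4-(tert-butyldimethylsilyloxy)benzaldehyde | CC(C)(C)[Si](C)(C)Oc1ccc(C=O)cc1 | starting material
11 | aldol adduct (C11/C13 undefined) | COC(=O)C1=CO[C@@H]2O[C@H]3C(C(O)c4ccc(O[Si](C)(C)C(C)(C)C)cc4)C(=O)O[C@]34C=C[C@H]1[C@H]24 | intermediate
12 | E-arylidene lactone, aryl OTBS | COC(=O)C1=CO[C@@H]2O[C@H]3/C(=C\c4ccc(O[Si](C)(C)C(C)(C)C)cc4)C(=O)O[C@]34C=C[C@H]1[C@H]24 | intermediate
13 | prismatomerin | COC(=O)C1=CO[C@@H]2O[C@H]3/C(=C\c4ccc(O)cc4)C(=O)O[C@]34C=C[C@H]1[C@H]24 | target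

## Totals

Total steps: 10. Longest linear sequence: 10 steps from genipin. Steps 3 and 4 can be telescoped into one pot.

## Three steps most likely to fail

1. **Step 4 (Rubottom α-hydroxylation).** Regioselectivity between the two double bonds of the dienol ether, convex-face delivery, and survival of the anomeric TBS group are all uncertain. Fallback: take the C1-protected genipin allylic alcohol through VO(acac)2/TBHP directed 7,8-epoxidation. Open the epoxide with PhSeNa, then H2O2 selenoxide syn-elimination (toward C6, the only possible side) gives the C8-OH/C6=C7 diol. Finally oxidise the primary C10 alcohol to the aldehyde.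
2. **Step 8 (aldol of the β-alkoxy lactone enolate).** The enolate can undergo E1cB ring-opening of the acetal back to butenolide **8**. Fallback: skip the separate oxa-Michael step and run a one-pot fluoride-triggered oxa-Michael/aldol on **8** with the aldehyde present. Here the enolate is generated in situ by C–O bond formation and captured immediately.
3. **Step 5 (acylation of the hindered tertiary α-hydroxy aldehyde).** Fallback: form the C10–C11 bond first by a Mukaiyama aldol of **5** with a silyl ketene acetal of tert-butyl acetate. Then lactonise the tertiary alkoxide onto the ester under acid. Set C10 by an oxidation/stereoselective-reduction sequence (DMP, then hydride delivery from the C7 face), and close the acetal with acid.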